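The larch run, made earlier with 1 equiv of partner, read 88.9% of starting material at 3.00 min. Alder, the flask in question, with 0.50 equiv, read 89.1% at the same time.

| flask | starting material | partner | second reagent | third reagent | remark | time |
|---|---|---|---|---|---|---|
| alder | 0.015 M (fed, over 2.0 min) | 0.50 equiv | 1.1 equiv | 1.5 equiv | the very flask that is asked about, followed so far; the fed solution adds 1.0 times the starting volume |  |
| larch | 0.015 M (fed, over 2.0 min) | 1 equiv | 1.1 equiv | 1.5 equiv | run made earlier; the fed solution adds 1.0 times the starting volume |  |
| flask | 0.015 M (fed, over 2.0 min) | 0.500 equiv | 1.10 equiv | 1.50 equiv | the fed solution adds 1.0 times the starting volume | 15 min |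

- alder (time / min: starting material / %, target / %): 0.500: 23.1, 0; 0.833: 36.7, 0; 1.50: 66.9, 0; 3.00: 89.1, 0.9; 6.00: 88.4, 0
- larch (time / min: starting material / %, target / %): 0.500: 22.0, 1.6; 1.50: 66.2, 0; 3.00: 88.9, 1.1; 4.00: 86.6, 2.5; 6.00: 84.9, 1.9

(readings scatter by 1 percentage point)

- amounts are per litre of the starting volume; all of the dose is in the solution fed
- percentages count the whole charge, also what has not yet gone in

1. amount of starting material in percent of the starting material charged, at 1.5 min, 5.0 min and 15 min

Target read no higher than 2.5% in either run, so I worked with the fraction left and not with the fraction made. The kept fraction is starting material present over starting material fed so far. The feed was over by 3.00 min, and alder's reading then put it at 89.1%.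

I applied that to the feed. At 1.5 min, 75.0% of the charge had gone in, so I expected 66.8%, and alder's own reading there was 66.9%.

After the feed, alder fell 0.7 percentage points by 6.00 min, against a scatter of 1 point. Reading between those points gave 88.6% at 5.0 min. The same straight line gave 86.3% at 15 min.

That line was the weak link. Larch fell 4 points over the same span, faster than alder, so the drift seemed to go with the partner and should slow as partner was used. I therefore took the middle between the end of the line and a flat stop at alder's last reading, 87.4%.

The forecast gave 66.7%, 87.8% and 83.5%, with the fall “possibly slowing as partner is used”. My last number stood higher.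

Alder gave 68.2%, 87.8% and 87.3%, and the forecast was right within its margin.

    starting material + partner → intermediate A (k = 1.70 M⁻¹ s⁻¹)
    second reagent + intermediate A → intermediate B (k = 0.410 M⁻¹ s⁻¹)
    third reagent + intermediate B ⇌ target (K = 20.0 M⁻¹, k = 0.0680 M⁻¹ s⁻¹)
    intermediate A → decomposed reagent (k = 0.00440 s⁻¹)
    2 partner → self-condensation product (k = 3.80 M⁻¹ s⁻¹)

Alder's kept fraction came to 90.9% at 1.5 min, and larch's reading, by the same division, gave 88.3% at 1.50 min. At 15 min alder's was 87.3%, with the partner, its limiting reagent, at 0% of its charge. Partner also condenses with itself. With that path taken away, alder's starting material ended 37 points lower, at 50.1%.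

The numbers in the tables are calculated with constants of no real substance.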